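A factor of 14.1 separates the rate over Monday's first interval from that over its last, yet X fell only to 70.1%.

| flask | X | G | remark | time |
|---|---|---|---|---|
| Monday's | 0.10 M | 0.35 mol% | the very flask that is asked about, followed so far |  |
| flask | 0.10 M | 0.35 mol% |  | 1.0 h |

- Monday's (time / min: Z / %, X / %): 4.00: 6.5, 93.4; 12.0: 16.8, 83.0; 20.0: 22.9, 76.8; 30.0: 27.2, 73.2; 50.0: 29.5, 70.1

(each reading ± 0.3 percentage points)

- additions leave the volume as it is
- a reading or a percentage of Z counts all its forms, free or not

- eta: at 1.0 h add X, 50.0% of the amount charged, then wait 1.0 h
- epsilon: change nothing and wait 1.0 h more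
- zeta: at 1.0 h add G, 50.0% of the amount charged, then wait 1.0 h

- Z, in percent of the X first charged, at 1.0 h
- the option that brings most further Z ("none" if no option brings more than 2 percentage points) (eta / epsilon / zeta / none)
- Z present, in percent of the X first charged, after epsilon
- Z present, in percent of the X first charged, after zeta

Per unit of X the rate still fell by a factor of 10.8, so the shrinking thing in this flask looks like the working catalyst, not X. Suppose Z holds G reversibly (product inhibition). Once cZ is large, cG then goes as the charge of G over cZ, and with a rate proportional to cX cG, one product stays constant: S, the binding number, Z times its rate of rise over X, read from the last interval as 0.0273 h⁻¹, within about 18.4% from scatter. Z squared then grows at 2 times S times X, and such a parabola bends like a stop without being one. This reckoning gives 30.6% now and 36.2% after epsilon. Eta, with X raised, gives 39.8%; zeta, with S raised in proportion to G, gives 38.8%. But fresh G enters unbound, and at Monday's first rate per X and per G it closes that gap in 1.76 min, whereas Monday's rate between 12.0 min and 20.0 min still stood at half its first value. So this reckoning puts zeta first.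

The forecast, holding that “A saturated catalyst approaching equilibrium fits best”, gives 30%, eta, 30.1% after epsilon and 30.1% after zeta. The flask gives 30.5%, then 34.2% after epsilon and 39.6% after zeta; the gains are 9.1 percentage points for zeta, 6 points for eta and 3.6 points for epsilon.

    X + G ⇌ Q (K = 94.0 M⁻¹, k = 1.10 M⁻¹ s⁻¹)
    Q → E (k = 0.490 s⁻¹)
    E → G + Z (k = 1.10 s⁻¹)
    G + Z ⇌ L (K = 770 M⁻¹, k = 0.0760 M⁻¹ s⁻¹)

At 0.100 h G stood at 70.2% with L at 9.62%, and by 0.500 h L held 81.3% of the catalyst. At 1.00 h L held 94.4% and G 4.55%, while Z crept on. Reckoned from the flask's own Z over epsilon's hour, S comes to 0.0174 h⁻¹, where the reading from Monday's last interval was 0.0273 h⁻¹. In the neighbour with 0.59 mol% of G, S in proportion to G becomes 0.0294 h⁻¹, and Z, going as its root, 39.6%; that flask gives 38.8%.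

(The runs were generated by integration with made-up constants, and the scatter is random.)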